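**Plan**

Numbering: ring carbons C1 (bears =CH2), C2, C3, C4 (CO2H), C5 (quaternary), C6, C7=C8 (cis), C9=C10 (CO2H on C10).
Retrosynthetic cuts, in order: the two esters; the ketone oxygen and the furan–alkyne bond of the C5 arm; the C1 methylene; C9=C10 (opens the ring); C1–C2; C7=C8; finally C3–C4 together with C5–C6.
Feature used: the neighbouring stereocentres C4 (H, CO2H) and C5 (CH3, arm), with carboxyl cis to methyl along C3–C4–C5–C6, are the two alkene carbons of an (E)-enal ester; a temporary C2–C7 bond makes C2–C3–C4–C5–C6–C7 a cyclohexene.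
Forward: a 2-silyloxydiene and the enal ester give that cyclohexene (the only carbocycle before the macrocycle). Ozonolysis of its C2=C7 enol ether frees a C2 acid and a C7 aldehyde. The arms are grown (formyl to alkyne, C7 to a Z-enal, C2 to a β-keto ester), the ten-membered ring closes at C9=C10, and methylenation, furan coupling, alkyne hydration and saponification finish.
Stereochemistry: C4 and C5 are both set in the catalytic enantioselective Diels–Alder step (relative configuration from the E alkene, absolute from the catalyst) and are not touched again; C7=C8 is Z from a Wittig reaction and the C9=C10 geometry is imposed by the ring.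

Key step: step 2

Assumption: the facial sense of the (S)-configured oxazaborolidinium catalyst is taken from its cycloadditions of 2-methylacrolein (diene adds to the Re face of the formyl-bearing carbon); if the sense proves opposite, the (R)-catalyst is used in the same way.

**Route**

Step 1
Reactants: 1 methyl vinyl ketone
Product: 2 2-(triisopropylsilyloxy)buta-1,3-diene
Conditions: TIPSOTf, Et3N, CH2Cl2, 0 °C to rt
Reagents that add atoms: triisopropylsilyl trifluoromethanesulfonate, CC(C)[Si](C(C)C)(C(C)C)OS(=O)(=O)C(F)(F)F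
Why: Soft enolisation of the enone (O-silylation by the silyl triflate, deprotonation of the methyl group by Et3N) is the standard silyl enol ether formation that turns methyl vinyl ketone into the 2-silyloxydiene.

Step 2
Reactants: 2 2-(triisopropylsilyloxy)buta-1,3-diene; 3 ethyl (E)-3-methyl-4-oxobut-2-enoate
Product: 4 ethyl (1R,6R)-6-formyl-6-methyl-3-[(triisopropylsilyl)oxy]cyclohex-3-ene-1-carboxylate
Conditions: (S)-3,3-diphenyl-1-(o-tolyl)tetrahydro-1H,3H-pyrrolo[1,2-c][1,3,2]oxazaborole (20 mol%), Tf2NH (18 mol%), CH2Cl2, −78 °C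
Reagents that add atoms: none
Why: The protonated oxazaborolidine binds the formyl oxygen of 3 (formyl C–H held by the ring oxygen) and lowers the LUMO of the s-trans enal, so the electron-rich diene 2 adds in a concerted, asynchronous, suprafacial [4+2] cycloaddition; the closest known reaction type is the oxazaborolidinium-catalysed Diels–Alder reaction of 2-substituted acroleins with 2-silyloxybutadienes. The cyclohexene closes by cycloaddition, the two new σ bonds (C3–C4 and C5–C6) forming on one face of the dienophile. C4 and C5 are set together: their relative configuration (ester trans to formyl, cis to methyl) is the E geometry of 3 carried through suprafacially, and their absolute configuration comes from the catalyst, whose aryl groups screen one face of the bound enal so that 2 adds to the Re face of the formyl-bearing carbon. The step needs face selectivity and one orientation; the orientation is secured because the catalyst activates only the aldehyde, so C4 (β to CHO) is the most electrophilic carbon and bonds to the nucleophilic CH2 terminus next to the silyloxy carbon, which places the silyloxy carbon para to C5. Endo/exo selectivity does not arise because the diene has no terminal substituent.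

Step 3
Reactants: 4 ethyl (1R,6R)-6-formyl-6-methyl-3-[(triisopropylsilyl)oxy]cyclohex-3-ene-1-carboxylate
Product: 5 ethyl (1R,6R)-6-ethynyl-6-methyl-3-[(triisopropylsilyl)oxy]cyclohex-3-ene-1-carboxylate
Conditions: dimethyl (1-diazo-2-oxopropyl)phosphonate, K2CO3, MeOH, 0 °C to rt
Reagents that add atoms: dimethyl (1-diazo-2-oxopropyl)phosphonate, COP(=O)(OC)C(=[N+]=[N-])C(C)=O
Why: Seyferth–Gilbert homologation in the Ohira–Bestmann form converts the non-enolisable neopentyl aldehyde into a terminal alkyne, an ozone-tolerant precursor of the arm ketone, under carbonate conditions that the TIPS enol ether and the hindered ester should tolerate.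

Step 4
Reactants: 5 ethyl (1R,6R)-6-ethynyl-6-methyl-3-[(triisopropylsilyl)oxy]cyclohex-3-ene-1-carboxylate
Product: 8 (3R,4R)-3-(ethoxycarbonyl)-4-ethynyl-4-methyl-6-oxohexanoic acid, via methoxy hydroperoxide silyl ester 6 (not isolated), via aldehyde silyl ester 7 (not isolated)
Conditions: O3, CH2Cl2/MeOH, Sudan red 7B, −78 °C; Me2S, −78 °C to rt; then AcOH/H2O/THF, rt
Reagents that add atoms: ozone, [O-][O+]=O
Why: Ozonolysis of a silyl enol ether to an oxo acid: ozone takes the electron-rich enol ether far faster than the alkyne (dye end-point), the oxygen-bearing carbon C2 leaves as the silyl ester and the C7 carbonyl oxide is trapped by methanol, reduced by Me2S to the aldehyde, and mild acid frees the C2 acid.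

Step 5
Reactants: 8 (3R,4R)-3-(ethoxycarbonyl)-4-ethynyl-4-methyl-6-oxohexanoic acid
Product: 9 (3R,4R,6Z)-7-(1,3-dioxolan-2-yl)-3-(ethoxycarbonyl)-4-ethynyl-4-methylhept-6-enoic acid
Conditions: (1,3-dioxolan-2-ylmethyl)triphenylphosphonium bromide (3.5 equiv), KHMDS (3.3 equiv), THF, −78 to 0 °C; aq. NaH2PO4
Reagents that add atoms: (1,3-dioxolan-2-ylmethyl)triphenylphosphonium bromide, [Br-].C1COC(C[P+](c2ccccc2)(c2ccccc2)c2ccccc2)O1
Why: Wittig olefination with a non-stabilised ylide under salt-free, low-temperature conditions is kinetically Z-selective and brings C8 and C9 with C9 already at the aldehyde level as a dioxolane; base is kept below the amount of phosphonium salt so that no free amide can epimerise C4, and one equivalent of ylide only parks the acid as its carboxylate.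

Step 6
Reactants: 9 (3R,4R,6Z)-7-(1,3-dioxolan-2-yl)-3-(ethoxycarbonyl)-4-ethynyl-4-methylhept-6-enoic acid
Product: 11 ethyl (2R,3R,5Z)-6-(1,3-dioxolan-2-yl)-3-ethynyl-2-(2-hydroxyethyl)-3-methylhex-5-enoate, via mixed carbonic anhydride 10 (not isolated)
Conditions: iBuOCOCl, N-methylmorpholine, THF, −15 °C; NaBH4, H2O, −15 to 0 °C; pH 7 work-up
Reagents that add atoms: none
Why: Activation as the mixed carbonic anhydride and NaBH4 reduction reduces the carboxylic acid chemoselectively beside the ethyl ester, acetal and alkyne; the γ-hydroxy ester is worked up cold at neutral pH and used at once so that it does not lactonise.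

Step 7
Reactants: 11 ethyl (2R,3R,5Z)-6-(1,3-dioxolan-2-yl)-3-ethynyl-2-(2-hydroxyethyl)-3-methylhex-5-enoate
Product: 12 ethyl (2R,3R,5Z)-6-(1,3-dioxolan-2-yl)-3-ethynyl-2-(2-iodoethyl)-3-methylhex-5-enoate
Conditions: PPh3, I2, imidazole, CH2Cl2, 0 °C
Reagents that add atoms: iodine, II
Why: Appel-type iodination displaces the alkoxyphosphonium ion by iodide (SN2 at the primary carbon) under imidazole buffering that spares the acetal and removes the lactonisation-prone hydroxyl.

Step 8
Reactants: 12 ethyl (2R,3R,5Z)-6-(1,3-dioxolan-2-yl)-3-ethynyl-2-(2-iodoethyl)-3-methylhex-5-enoate; 13 methyl 3-chloro-3-oxopropanoate (methyl malonyl chloride)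
Product: 15 ethyl (2R,3R,5Z)-6-(1,3-dioxolan-2-yl)-3-ethynyl-2-(5-methoxy-3,5-dioxopentyl)-3-methylhex-5-enoate, via alkylzinc iodide 14 (not isolated)
Conditions: Zn dust (activated with BrCH2CH2Br, Me3SiCl), LiCl, THF, 35 °C; then 13, Pd(PPh3)4 (5 mol%), THF, 0 °C to rt
Reagents that add atoms: none
Why: Zinc inserts into the primary C–I bond of this 4-iodobutanoate-type iodide and the ester-tolerant alkylzinc is acylated by the acid chloride in a Negishi acylation (oxidative addition of the acyl chloride, transmetalation, reductive elimination), palladium catalysis being chosen over copper mediation to avoid carbometalation of the alkyne.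

Step 9
Reactants: 15 ethyl (2R,3R,5Z)-6-(1,3-dioxolan-2-yl)-3-ethynyl-2-(5-methoxy-3,5-dioxopentyl)-3-methylhex-5-enoate
Product: 16 ethyl (2R,3R,5Z)-3-ethynyl-2-(5-methoxy-3,5-dioxopentyl)-3-methyl-7-oxohept-5-enoate
Conditions: PPTS (0.2 equiv), acetone/H2O (10:1), rt to 40 °C
Reagents that add atoms: water, O
Why: Acid-catalysed hydrolysis of the allylic dioxolane through its stabilised oxocarbenium ion should proceed under pyridinium buffering mild enough to leave the Z-alkene, the β-keto ester and the ethyl ester untouched.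

Step 10
Reactants: 16 ethyl (2R,3R,5Z)-3-ethynyl-2-(5-methoxy-3,5-dioxopentyl)-3-methyl-7-oxohept-5-enoate
Product: 18 5-ethyl 1-methyl (1E,5R,6R,8Z)-6-ethynyl-6-methyl-2-oxocyclodeca-1(10),8-diene-1,5-dicarboxylate, via aldol adduct 17 (not isolated)
Conditions: piperidine (0.2 equiv), AcOH (0.2 equiv), 4 Å MS, CH2Cl2 (1 mM, slow addition of 16), rt to 40 °C
Reagents that add atoms: none
Why: Intramolecular Knoevenagel condensation: the β-keto ester carbon C10 adds to the amine-activated aldehyde C9 and the adduct dehydrates to the cross-conjugated dienone, with high dilution, the cis C7=C8 bond and the vicinal C4/C5 substitution favouring ring closure and the ten-membered ring allowing only the C9=C10 geometry with C8 cis to C1.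

Step 11
Reactants: 18 5-ethyl 1-methyl (1E,5R,6R,8Z)-6-ethynyl-6-methyl-2-oxocyclodeca-1(10),8-diene-1,5-dicarboxylate
Product: 19 5-ethyl 1-methyl (1E,5R,6R,8Z)-6-ethynyl-6-methyl-2-methylidenecyclodeca-1(10),8-diene-1,5-dicarboxylate
Conditions: Cp2Ti(μ-Cl)(μ-CH2)AlMe2 (1.2 equiv), pyridine (cat.), THF/toluene, −40 to 0 °C
Reagents that add atoms: Tebbe reagent, C[Al-]1(C)C[Ti]([Cl+]1)(C1C=CC=C1)C1C=CC=C1
Why: Tebbe methylenation ([2+2] addition of the titanium methylidene to the C1 carbonyl and cycloreversion driven by the Ti–O bond) is non-basic and non-nucleophilic, so it should avoid conjugate addition to the alkylidene keto ester and take the ketone before the esters; it is run while the arm is still an alkyne because C1 must be the only ketone in the molecule.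

Step 12
Reactants: 19 5-ethyl 1-methyl (1E,5R,6R,8Z)-6-ethynyl-6-methyl-2-methylidenecyclodeca-1(10),8-diene-1,5-dicarboxylate; 20 3-bromofuran
Product: 21 5-ethyl 1-methyl (1E,5R,6R,8Z)-6-[(furan-3-yl)ethynyl]-6-methyl-2-methylidenecyclodeca-1(10),8-diene-1,5-dicarboxylate
Conditions: PdCl2(PPh3)2 (5 mol%), CuI (10 mol%), Et3N, THF, 50 °C
Reagents that add atoms: none
Why: Sonogashira coupling (oxidative addition of the bromofuran to zerovalent palladium, transmetalation from the copper acetylide, reductive elimination) joins the furan to the terminal alkyne beside esters and the triene, and is placed after the ozonolysis because a furan would not survive ozone.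

Step 13
Reactants: 21 5-ethyl 1-methyl (1E,5R,6R,8Z)-6-[(furan-3-yl)ethynyl]-6-methyl-2-methylidenecyclodeca-1(10),8-diene-1,5-dicarboxylate
Product: 22 5-ethyl 1-methyl (1E,5R,6S,8Z)-6-[2-(furan-3-yl)-2-oxoethyl]-6-methyl-2-methylidenecyclodeca-1(10),8-diene-1,5-dicarboxylate
Conditions: (Ph3P)AuNTf2 (5 mol%), 1,4-dioxane/H2O (10:1), 60 °C
Reagents that add atoms: water, O
Why: Gold-catalysed Markovnikov hydration of an aryl alkyne: water should add to the gold-activated triple bond at the carbon bearing the electron-rich 3-furyl group, which best carries positive charge and is remote from the quaternary centre, and protodeauration with tautomerisation gives the furyl ketone.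

Step 14
Reactants: 22 5-ethyl 1-methyl (1E,5R,6S,8Z)-6-[2-(furan-3-yl)-2-oxoethyl]-6-methyl-2-methylidenecyclodeca-1(10),8-diene-1,5-dicarboxylate
Product: 23 (1E,5R,6S,8Z)-6-[2-(furan-3-yl)-2-oxoethyl]-6-methyl-2-methylidenecyclodeca-1(10),8-diene-1,5-dicarboxylic acid (CNP0137484.1)
Conditions: LiOH·H2O (6 equiv), THF/H2O (2:1), rt to 40 °C; then 1 M HCl to pH 3
Reagents that add atoms: lithium hydroxide, [Li+].[OH-]
Why: Saponification of both esters by acyl–oxygen cleavage and acidification gives the diacid; C5 is quaternary and C4 can no longer epimerise once its carboxylate has formed.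

**Compound list**

1 | methyl vinyl ketone | CC(=O)C=C | starting material
2 | 2-(triisopropylsilyloxy)buta-1,3-diene | C=CC(=C)O[Si](C(C)C)(C(C)C)C(C)C | intermediate
3 | ethyl (E)-3-methyl-4-oxobut-2-enoate | CCOC(=O)/C=C(\C)C=O | starting material
4 | ethyl (1R,6R)-6-formyl-6-methyl-3-[(triisopropylsilyl)oxy]cyclohex-3-ene-1-carboxylate | C1(O[Si](C(C)C)(C(C)C)C(C)C)C[C@@H](C(=O)OCC)[C@](C)(C=O)CC=1 | intermediate
5 | ethyl (1R,6R)-6-ethynyl-6-methyl-3-[(triisopropylsilyl)oxy]cyclohex-3-ene-1-carboxylate | C1(O[Si](C(C)C)(C(C)C)C(C)C)C[C@@H](C(=O)OCC)[C@](C)(C#C)CC=1 | intermediate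
6 | triisopropylsilyl (3R,4R)-3-(ethoxycarbonyl)-4-ethynyl-6-hydroperoxy-6-methoxy-4-methylhexanoate (C6 epimers) | CC(C)[Si](C(C)C)(C(C)C)OC(=O)C[C@@H](C(=O)OCC)[C@](C)(C#C)CC(OC)OO | intermediate
7 | triisopropylsilyl (3R,4R)-3-(ethoxycarbonyl)-4-ethynyl-4-methyl-6-oxohexanoate | CC(C)[Si](C(C)C)(C(C)C)OC(=O)C[C@@H](C(=O)OCC)[C@](C)(C#C)CC=O | intermediate
8 | (3R,4R)-3-(ethoxycarbonyl)-4-ethynyl-4-methyl-6-oxohexanoic acid | OC(=O)C[C@@H](C(=O)OCC)[C@](C)(C#C)CC=O | intermediate
9 | (3R,4R,6Z)-7-(1,3-dioxolan-2-yl)-3-(ethoxycarbonyl)-4-ethynyl-4-methylhept-6-enoic acid | OC(=O)C[C@@H](C(=O)OCC)[C@](C)(C#C)C/C=C\C1OCCO1 | intermediate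
10 | isobutyl carbonic anhydride of acid 9 | CC(C)COC(=O)OC(=O)C[C@@H](C(=O)OCC)[C@](C)(C#C)C/C=C\C1OCCO1 | intermediate
11 | ethyl (2R,3R,5Z)-6-(1,3-dioxolan-2-yl)-3-ethynyl-2-(2-hydroxyethyl)-3-methylhex-5-enoate | OCC[C@@H](C(=O)OCC)[C@](C)(C#C)C/C=C\C1OCCO1 | intermediate
12 | ethyl (2R,3R,5Z)-6-(1,3-dioxolan-2-yl)-3-ethynyl-2-(2-iodoethyl)-3-methylhex-5-enoate | ICC[C@@H](C(=O)OCC)[C@](C)(C#C)C/C=C\C1OCCO1 | intermediate
13 | methyl 3-chloro-3-oxopropanoate (methyl malonyl chloride) | COC(=O)CC(=O)Cl | starting material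
14 | alkylzinc iodide from 12 (zinc on the former iodo carbon) | I[Zn]CC[C@@H](C(=O)OCC)[C@](C)(C#C)C/C=C\C1OCCO1 | intermediate
15 | ethyl (2R,3R,5Z)-6-(1,3-dioxolan-2-yl)-3-ethynyl-2-(5-methoxy-3,5-dioxopentyl)-3-methylhex-5-enoate | COC(=O)CC(=O)CC[C@@H](C(=O)OCC)[C@](C)(C#C)C/C=C\C1OCCO1 | intermediate
16 | ethyl (2R,3R,5Z)-3-ethynyl-2-(5-methoxy-3,5-dioxopentyl)-3-methyl-7-oxohept-5-enoate | COC(=O)CC(=O)CC[C@@H](C(=O)OCC)[C@](C)(C#C)C/C=C\C=O | intermediate
17 | 5-ethyl 1-methyl (5R,6R,8Z)-6-ethynyl-10-hydroxy-6-methyl-2-oxocyclodec-8-ene-1,5-dicarboxylate (C1/C10 stereoisomers) | O=C1CC[C@@H](C(=O)OCC)[C@](C)(C#C)C/C=C\C(O)C1C(=O)OC | intermediate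
18 | 5-ethyl 1-methyl (1E,5R,6R,8Z)-6-ethynyl-6-methyl-2-oxocyclodeca-1(10),8-diene-1,5-dicarboxylate | O=C1CC[C@@H](C(=O)OCC)[C@](C)(C#C)C/C=C\C=C/1C(=O)OC | intermediate
19 | 5-ethyl 1-methyl (1E,5R,6R,8Z)-6-ethynyl-6-methyl-2-methylidenecyclodeca-1(10),8-diene-1,5-dicarboxylate | C=C1CC[C@@H](C(=O)OCC)[C@](C)(C#C)C/C=C\C=C/1C(=O)OC | intermediate
20 | 3-bromofuran | Brc1ccoc1 | starting material
21 | 5-ethyl 1-methyl (1E,5R,6R,8Z)-6-[(furan-3-yl)ethynyl]-6-methyl-2-methylidenecyclodeca-1(10),8-diene-1,5-dicarboxylate | C=C1CC[C@@H](C(=O)OCC)[C@](C)(C#Cc2ccoc2)C/C=C\C=C/1C(=O)OC | intermediate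
22 | 5-ethyl 1-methyl (1E,5R,6S,8Z)-6-[2-(furan-3-yl)-2-oxoethyl]-6-methyl-2-methylidenecyclodeca-1(10),8-diene-1,5-dicarboxylate | C=C1CC[C@@H](C(=O)OCC)[C@](C)(CC(=O)c2ccoc2)C/C=C\C=C/1C(=O)OC | intermediate
23 | (1E,5R,6S,8Z)-6-[2-(furan-3-yl)-2-oxoethyl]-6-methyl-2-methylidenecyclodeca-1(10),8-diene-1,5-dicarboxylic acid | C=C1CC[C@@H](C(=O)O)[C@](C)(CC(=O)c2ccoc2)C/C=C\C=C/1C(=O)O | target

**Step count and risks**

Total steps: 14. Longest linear sequence: 14 steps (1 to 23).

Step 10. Ring closure to a ten-membered ring may lose to intermolecular condensation, and the amine catalyst may isomerise the Z-enal through its iminium ion so that the reacting ends no longer meet. Fallback (sets out from 16, returns at 18): the ring is closed by C-alkylation instead of condensation. The aldehyde of 16 is reduced with LiAlH(OtBu)3 (THF, −78 °C, the β-keto ester being parked as its enolate) to the Z-allylic alcohol F1, which CBr4/PPh3 converts into the Z-allylic bromide F2. Cs2CO3 in MeCN at high dilution then joins C10 to C9, as in known macrocyclic alkylations of 1,3-dicarbonyl compounds by allylic halides, and gives the ten-membered β-keto ester F3. Selenenylation (PhSeCl, pyridine) gives the phenylselanyl keto ester F4, H2O2 oxidises it to the selenoxide F5, and syn-elimination towards C9 gives 18.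

Step 13. Water may be delivered to the wrong alkyne carbon if the C4 ester carbonyl takes part as a neighbouring group, or the gold-activated alkyne may be captured by the C7=C8 alkene. Fallback (sets out from 19, returns at 22; steps 12 and 13 are then not needed): the ketone oxygen is placed by C–C bond formation and not by alkyne polarisation. Anti-Markovnikov hydration of the terminal alkyne of 19 ([CpRu(MeCN)3]PF6 with 5,5'-bis(trifluoromethyl)-2,2'-bipyridine, aqueous NMP) gives the aldehyde F6. Nozaki–Hiyama–Kishi addition of 3-iodofuran (CrCl2, catalytic NiCl2, DMF), which is selective for aldehydes beside esters, gives the furyl carbinol F7 as a mixture of epimers. Dess–Martin periodinane (NaHCO3, CH2Cl2) oxidises it to 22.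

Step 8 (with its feeder steps 6 and 7). The γ-hydroxy ester 11 may lactonise before it is iodinated, the alkylzinc may be protonated by the acidic β-keto ester as it forms, or the acid chloride may be lost as a ketene. Fallback (sets out from 9, returns at 15; replaces steps 6 to 8): Arndt–Eistert homologation followed by a Masamune-type acylation. The mixed anhydride 10 is treated with diazomethane to give the diazoketone F8. Photochemical Wolff rearrangement in wet THF passes through the ketene F9 to the homologous acid F10. Carbonyldiimidazole gives the acyl imidazolide F11, which potassium methyl malonate with MgCl2 and Et3N converts, with decarboxylation, into 15. In this variant the carbon brought by diazomethane becomes C2 and the ozonolysis-derived carboxyl carbon becomes C1; the constitution and configuration of 15 are unchanged.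

**Further compounds**

F1 | step 10 | ethyl (2R,3R,5Z)-3-ethynyl-7-hydroxy-2-(5-methoxy-3,5-dioxopentyl)-3-methylhept-5-enoate | COC(=O)CC(=O)CC[C@@H](C(=O)OCC)[C@](C)(C#C)C/C=C\CO
F2 | step 10 | ethyl (2R,3R,5Z)-7-bromo-3-ethynyl-2-(5-methoxy-3,5-dioxopentyl)-3-methylhept-5-enoate | COC(=O)CC(=O)CC[C@@H](C(=O)OCC)[C@](C)(C#C)C/C=C\CBr
F3 | step 10 | 5-ethyl 1-methyl (5R,6R,8Z)-6-ethynyl-6-methyl-2-oxocyclodec-8-ene-1,5-dicarboxylate (C1 epimers) | O=C1CC[C@@H](C(=O)OCC)[C@](C)(C#C)C/C=C\CC1C(=O)OC
F4 | step 10 | 5-ethyl 1-methyl (5R,6R,8Z)-6-ethynyl-6-methyl-2-oxo-1-(phenylselanyl)cyclodec-8-ene-1,5-dicarboxylate (C1 epimers) | O=C1CC[C@@H](C(=O)OCC)[C@](C)(C#C)C/C=C\CC1([Se]c2ccccc2)C(=O)OC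
F5 | step 10 | 5-ethyl 1-methyl (5R,6R,8Z)-1-(benzeneseleninyl)-6-ethynyl-6-methyl-2-oxocyclodec-8-ene-1,5-dicarboxylate (stereoisomers at C1 and Se) | O=C1CC[C@@H](C(=O)OCC)[C@](C)(C#C)C/C=C\CC1([Se](=O)c2ccccc2)C(=O)OC
F6 | step 13 | 5-ethyl 1-methyl (1E,5R,6S,8Z)-6-methyl-2-methylidene-6-(2-oxoethyl)cyclodeca-1(10),8-diene-1,5-dicarboxylate | C=C1CC[C@@H](C(=O)OCC)[C@](C)(CC=O)C/C=C\C=C/1C(=O)OC
F7 | step 13 | 5-ethyl 1-methyl (1E,5R,6S,8Z)-6-[2-(furan-3-yl)-2-hydroxyethyl]-6-methyl-2-methylidenecyclodeca-1(10),8-diene-1,5-dicarboxylate (carbinol epimers) | C=C1CC[C@@H](C(=O)OCC)[C@](C)(CC(O)c2ccoc2)C/C=C\C=C/1C(=O)OC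
F8 | step 8 | ethyl (2R,3R,5Z)-2-(3-diazo-2-oxopropyl)-6-(1,3-dioxolan-2-yl)-3-ethynyl-3-methylhex-5-enoate | [N-]=[N+]=CC(=O)C[C@@H](C(=O)OCC)[C@](C)(C#C)C/C=C\C1OCCO1
F9 | step 8 | ethyl (2R,3R,5Z)-6-(1,3-dioxolan-2-yl)-3-ethynyl-3-methyl-2-(3-oxoprop-2-en-1-yl)hex-5-enoate | O=C=CC[C@@H](C(=O)OCC)[C@](C)(C#C)C/C=C\C1OCCO1
F10 | step 8 | (4R,5R,7Z)-8-(1,3-dioxolan-2-yl)-4-(ethoxycarbonyl)-5-ethynyl-5-methyloct-7-enoic acid | OC(=O)CC[C@@H](C(=O)OCC)[C@](C)(C#C)C/C=C\C1OCCO1
F11 | step 8 | ethyl (2R,3R,5Z)-6-(1,3-dioxolan-2-yl)-3-ethynyl-2-[3-(1H-imidazol-1-yl)-3-oxopropyl]-3-methylhex-5-enoate | O=C(n1ccnc1)CC[C@@H](C(=O)OCC)[C@](C)(C#C)C/C=C\C1OCCO1
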